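**Retrosynthetic overview**

1. Feature: with the chain numbered C1 (benzylic CH2) to C15 (carbinol carbon), the Z C2=C3 alkene (C1 and C4 cis, methyl on C3) lies β,γ to the C5 ketone. Together with an oxygen on C5 it is the O–C1–C2–C3–C4–C5 ring of a 4-methyl-5,6-dihydro-2H-pyran-2-one, in which this alkene can only be Z.
2. Late disconnections: hydroquinone from its dimethyl ether through the quinone; C5 and C12 ketones from carbinols; C12–C13 by alkenyllithium addition to a C12 aldehyde; aryl–C1 by arylcopper substitution of the C1 allylic bromide obtained by reductive opening of the pyranone.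
3. Key disconnection: C4–C5 and the lactone C–O bond, by vinylogous aldol–lactonisation of the 3-methylbut-2-enoic acid dianion with the C5 aldehyde of the cyclopentane core.
4. Core: the cis vicinal quaternary carbons C7 and C11 come from the Weiss–Cook bicyclo[3.3.0]octanedione of biacetyl, through mono-deoxygenation, enantiotopic enolisation by a chiral lithium amide, ozonolysis to a δ-lactone and Weinreb opening.
5. Ring order: two fused cyclopentanes (Weiss–Cook); one is cleaved, reclosed as a δ-lactone and opened; then the dihydropyranone (key step), later opened; the benzene ring is brought in intact.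

Key step: step 10

Assumption: the (R,R) lithium amide is taken to remove the proton that gives the (1R,5S) silyl enol ether of step 5 (sense assigned by analogy with other meso cyclic ketones; if it is opposite, the (S,S) amide is used and nothing else changes); the C5 and C12 carbinol centres are carried as epimer mixtures and left undefined in the SMILES because both become ketones.

**Route**

Step 1
Reactants: 1 biacetyl (butane-2,3-dione); 2 dimethyl 3-oxopentanedioate (2 equiv)
Product: 3 tetramethyl cis-3,7-dihydroxy-1,5-dimethylbicyclo[3.3.0]octa-2,6-diene-2,4,6,8-tetracarboxylate (bis-enol form; C4 and C8 undefined)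
Conditions: NaHCO3, H2O (pH 8.3), rt
Reagents that add atoms: none
Why: Weiss–Cook condensation (two aldol/Michael sequences of the oxoglutarate on the 1,2-diketone) closes both five-membered rings, and the bicyclo[3.3.0]octane can only be cis-fused, which places the two methyl groups cis.

Step 2
Reactants: 3 tetraester
Product: 4 cis-1,5-dimethylbicyclo[3.3.0]octane-3,7-dione
Conditions: 1 M HCl, AcOH, reflux
Reagents that add atoms: none
Why: Acid hydrolysis and decarboxylation of the four β-keto ester groups should leave the diketone with the ring fusion untouched.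

Step 3
Reactants: 4 diketone
Product: 5 7,7-(ethylenedioxy)-cis-1,5-dimethylbicyclo[3.3.0]octan-3-one (monoketal)
Conditions: HOCH2CH2OH (1 equiv), p-TsOH (cat.), benzene, reflux, Dean–Stark
Reagents that add atoms: ethane-1,2-diol OCCO
Why: Acid-catalysed ketalisation with one equivalent of diol should give a statistical mixture from which the monoketal is separated, the diketone and bis-ketal being recycled.

Step 4
Reactants: 5 monoketal
Product: 8 cis-1,5-dimethylbicyclo[3.3.0]octan-3-one (meso), via hydrazone 6 (not isolated), via deoxygenated ketal 7 (not isolated)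
Conditions: N2H4·H2O, KOH, diethylene glycol, 130 → 200 °C; then 2 M HCl, THF, rt on the crude ketal
Reagents that add atoms: water O
Why: Wolff–Kishner reduction (Huang–Minlon variant) removes the free ketone under base that the ketal tolerates, and acid hydrolysis then unmasks the other carbonyl to give the meso ketone.

Step 5
Reactants: 8 meso ketone
Product: 9 (1R,5S)-1,5-dimethyl-3-(trimethylsilyloxy)bicyclo[3.3.0]oct-2-ene
Conditions: (R,R)-[PhCH(Me)]2NLi (from the amine and n-BuLi), LiCl, Me3SiCl (in situ quench), THF, −100 → −78 °C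
Reagents that add atoms: chlorotrimethylsilane C[Si](C)(C)Cl
Why: Enantioselective deprotonation of a meso ketone by a C2-symmetric chiral lithium amide with internal silyl trapping chooses one of the two enantiotopic α-CH2 groups and thereby fixes the absolute configuration of both quaternary carbons.

Step 6
Reactants: 9 silyl enol ether
Product: 12 (4aS,7aS)-4a,7a-dimethylhexahydrocyclopenta[c]pyran-3(1H)-one, via methoxy hydroperoxide silyl ester 10 (not isolated), via hydroxy acid 11 (not isolated)
Conditions: O3, CH2Cl2/MeOH, −78 °C; NaBH4, −78 °C → rt; 2 M HCl, rt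
Reagents that add atoms: ozone [O-][O+]=O
Why: Ozonolysis of the silyl enol ether cleaves the enol C=C into a silyl ester and a masked aldehyde on the neighbouring quaternary carbon; hydride work-up gives the hydroxy acid, which lactonises on acidification without touching a stereocentre.

Step 7
Reactants: 12 lactone
Product: 13 2-[(1S,2S)-2-(hydroxymethyl)-1,2-dimethylcyclopentyl]-N-methoxy-N-methylacetamide
Conditions: MeNH(OMe)·HCl, AlMe3, CH2Cl2, 0 °C → rt; aq. KNa tartrate; crude product taken on at once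
Reagents that add atoms: N,O-dimethylhydroxylamine hydrochloride CNOC.Cl
Why: Aluminium amide aminolysis (Weinreb opening) of the lactone places the two-carbon arm at the amide level and frees the neopentyl hydroxyl of the one-carbon arm, which differentiates the two arms.

Step 8
Reactants: 13 hydroxy amide
Product: 14 2-[(1S,2S)-2-(tert-butyldimethylsilyloxymethyl)-1,2-dimethylcyclopentyl]-N-methoxy-N-methylacetamide
Conditions: t-BuMe2SiOTf, 2,6-lutidine, CH2Cl2, −78 → 0 °C
Reagents that add atoms: tert-butyldimethylsilyl trifluoromethanesulfonate CC(C)(C)[Si](C)(C)OS(=O)(=O)C(F)(F)F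
Why: Silylation of the hindered neopentyl alcohol with the silyl triflate should be fast at low temperature and should forestall reclosure to the lactone.

Step 9
Reactants: 14 silyl ether amide
Product: 15 2-[(1S,2S)-2-(tert-butyldimethylsilyloxymethyl)-1,2-dimethylcyclopentyl]acetaldehyde
Conditions: i-Bu2AlH, THF, −78 °C; aq. KNa tartrate
Reagents that add atoms: none
Why: Hydride reduction of a Weinreb amide stops at the chelated tetrahedral intermediate and releases the C5 aldehyde on work-up.

Step 10
Reactants: 15 core aldehyde; 16 3-methylbut-2-enoic acid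
Product: 19 6-{[(1S,2S)-2-(tert-butyldimethylsilyloxymethyl)-1,2-dimethylcyclopentyl]methyl}-4-methyl-5,6-dihydro-2H-pyran-2-one (both C6 epimers), via dilithium dienolate 17 (not isolated), via Z hydroxy acid 18 (not isolated)
Conditions: 16, LiN(i-Pr)2 (2.1 equiv), THF, −78 → 0 °C; 15, −78 °C, then 45 °C; 1 M HCl to pH 3, 0 °C; PPTS (cat.), CH2Cl2, rt; NaHCO3 wash
Reagents that add atoms: none
Why: Two equivalents of LiN(i-Pr)2 turn 16 into the delocalised dienolate dianion 17, which first adds to the aldehyde of 15 through its α-carbon; that aldolate reverts on warming whereas attack through the terminal γ-carbon (C4) does not, so the mixture should drain into the δ-hydroxy acid 18 with the C4–C5 bond made. The closest known reaction type is the vinylogous aldol addition of the 3-methylbut-2-enoic acid dianion to aldehydes and ketones, which is known to end in 4-methyl-5,6-dihydro-2H-pyran-2-ones. The ring closes by 6-exo-trig acyl substitution of the C5 hydroxyl on the C1 carboxyl (lactonisation) under mild acid. The only new stereocentre is the C5 carbinol, formed without control and needing none, since both epimers converge on the C5 ketone in step 24. The step needs γ- over α-regioselectivity, secured by the thermodynamic equilibration, and Z geometry at C2=C3, secured because only the acid with C1 and C4 cis can lactonise while any E acid stays in the NaHCO3 wash. Enolisation of 15 is held back by its neopentyl-type α-CH2, and the silyl ether is inert to the dianion.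

Step 11
Reactants: 19 dihydropyranone
Product: 20 (2Z)-6-[(1S,2S)-2-(tert-butyldimethylsilyloxymethyl)-1,2-dimethylcyclopentyl]-3-methylhex-2-ene-1,5-diol
Conditions: i-Bu2AlH (4 equiv), CH2Cl2, −78 °C → rt; aq. KNa tartrate
Reagents that add atoms: none
Why: 1,2-Reduction of the unsaturated lactone through the lactol should give the diol with the ring-derived Z alkene intact.

Step 12
Reactants: 20 Z diol
Product: 21 (2Z)-6-[(1S,2S)-2-(tert-butyldimethylsilyloxymethyl)-1,2-dimethylcyclopentyl]-5-hydroxy-3-methylhex-2-en-1-yl acetate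
Conditions: AcCl, 2,4,6-collidine, CH2Cl2, −78 °C
Reagents that add atoms: acetyl chloride CC(=O)Cl
Why: Selective acylation at low temperature should take the unhindered primary allylic hydroxyl and leave the secondary C5 hydroxyl free.

Step 13
Reactants: 21 monoacetate
Product: 22 (2Z)-6-[(1S,2S)-2-(tert-butyldimethylsilyloxymethyl)-1,2-dimethylcyclopentyl]-3-methyl-5-(triisopropylsilyloxy)hex-2-en-1-yl acetate
Conditions: i-Pr3SiOTf, 2,6-lutidine, CH2Cl2, 0 °C → rt
Reagents that add atoms: triisopropylsilyl trifluoromethanesulfonate CC(C)[Si](C(C)C)(C(C)C)OS(=O)(=O)C(F)(F)F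
Why: Silylation of the C5 hydroxyl blocks its cyclisation onto C1 in the later bromide and gives an ether that outlasts the primary tert-butyldimethylsilyl ether under acid.

Step 14
Reactants: 22 acetate
Product: 23 (2Z)-6-[(1S,2S)-2-(tert-butyldimethylsilyloxymethyl)-1,2-dimethylcyclopentyl]-3-methyl-5-(triisopropylsilyloxy)hex-2-en-1-ol
Conditions: K2CO3 (cat.), MeOH, 0 °C → rt
Reagents that add atoms: none
Why: Base-catalysed transesterification removes the acetate while both silyl ethers are stable.

Step 15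
Reactants: 23 allylic alcohol
Product: 24 tert-butyl{[(1S,2S)-2-[(4Z)-6-bromo-4-methyl-2-(triisopropylsilyloxy)hex-4-en-1-yl]-1,2-dimethylcyclopentyl]methoxy}dimethylsilane
Conditions: CBr4, PPh3, CH2Cl2, 0 °C; used at once
Reagents that add atoms: tetrabromomethane BrC(Br)(Br)Br
Why: Appel bromination of a primary allylic alcohol proceeds by SN2 at C1 under neutral conditions and should keep the alkene position and Z geometry.

Step 16
Reactants: 25 4-methoxy-2-methylphenol
Product: 26 2-bromo-4-methoxy-6-methylphenol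
Conditions: Br2, CH2Cl2, 0 °C
Reagents that add atoms: bromine BrBr
Why: Electrophilic bromination is directed by the free hydroxyl to its only open ortho position, the para position and the other ortho position being occupied.

Step 17
Reactants: 26 bromophenol
Product: 27 1-bromo-2,5-dimethoxy-3-methylbenzene
Conditions: MeI, K2CO3, acetone, reflux
Reagents that add atoms: iodomethane CI
Why: Williamson O-methylation of the phenol gives the hydroquinone dimethyl ether that tolerates organometallic steps and is later removed oxidatively.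

Step 18
Reactants: 27 aryl bromide; 24 allylic bromide
Product: 30 tert-butyl{[(1S,2S)-2-[(4Z)-6-(2,5-dimethoxy-3-methylphenyl)-4-methyl-2-(triisopropylsilyloxy)hex-4-en-1-yl]-1,2-dimethylcyclopentyl]methoxy}dimethylsilane, via aryllithium 28 (not isolated), via arylcopper 29 (not isolated)
Conditions: 27, n-BuLi, THF, −78 °C; CuBr·SMe2, −78 → −40 °C; 24, −78 → 0 °C
Reagents that add atoms: none
Why: Bromine–lithium exchange and transmetalation give an arylcopper that substitutes primary allylic bromides at the α-carbon (SN2) with retention of alkene geometry, as in aryl prenylations and geranylations.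

Step 19
Reactants: 30 coupled bis-silyl ether
Product: 31 [(1S,2S)-2-[(4Z)-6-(2,5-dimethoxy-3-methylphenyl)-4-methyl-2-(triisopropylsilyloxy)hex-4-en-1-yl]-1,2-dimethylcyclopentyl]methanol
Conditions: camphorsulfonic acid (cat.), MeOH/CH2Cl2, 0 °C → rt
Reagents that add atoms: none
Why: Acid-catalysed methanolysis should cleave the primary tert-butyldimethylsilyl ether and leave the much more stable secondary triisopropylsilyl ether at C5.

Step 20
Reactants: 31 C12 alcohol
Product: 32 (1S,2S)-2-[(4Z)-6-(2,5-dimethoxy-3-methylphenyl)-4-methyl-2-(triisopropylsilyloxy)hex-4-en-1-yl]-1,2-dimethylcyclopentane-1-carbaldehyde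
Conditions: Dess–Martin periodinane, pyridine, CH2Cl2, rt
Reagents that add atoms: none
Why: Dess–Martin oxidation converts the neopentyl primary alcohol into the non-enolisable C12 aldehyde under buffered conditions.

Step 21
Reactants: 33 2-methylbut-3-yn-2-ol
Product: 34 (3E)-2-methyl-4-(tributylstannyl)but-3-en-2-ol
Conditions: Bu3SnH, PdCl2(PPh3)2 (cat.), THF, 0 °C → rt
Reagents that add atoms: tributylstannane CCCC[SnH](CCCC)CCCC
Why: Palladium-catalysed syn hydrostannation of the terminal alkyne places tin at the unhindered terminus and should give the E alkenylstannane, the minor internal regioisomer being removed by chromatography.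

Step 22
Reactants: 34 alkenylstannane; 32 C12 aldehyde
Product: 36 (2E)-1-[(1S,2S)-2-[(4Z)-6-(2,5-dimethoxy-3-methylphenyl)-4-methyl-2-(triisopropylsilyloxy)hex-4-en-1-yl]-1,2-dimethylcyclopentyl]-4-methylpent-2-ene-1,4-diol (C12 epimers), via dilithio alkenyl alkoxide 35 (not isolated)
Conditions: 34, n-BuLi (2 equiv), THF, −78 → 0 °C; 32, −78 °C; H2O
Reagents that add atoms: none
Why: Deprotonation and tin–lithium exchange give the E alkenyllithium with retention of geometry, which adds 1,2 to the hindered aldehyde to form C12–C13; the carbinol configuration is irrelevant because C12 is oxidised.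

Step 23
Reactants: 36 diol silyl ether
Product: 37 (2E)-1-[(1S,2S)-2-[(4Z)-6-(2,5-dimethoxy-3-methylphenyl)-2-hydroxy-4-methylhex-4-en-1-yl]-1,2-dimethylcyclopentyl]-4-methylpent-2-ene-1,4-diol
Conditions: Bu4NF, THF, rt
Reagents that add atoms: none
Why: Fluoride cleaves the secondary triisopropylsilyl ether and frees the C5 carbinol while no ketone is yet present.

Step 24
Reactants: 37 triol
Product: 38 (2E)-1-[(1S,2S)-2-[(4Z)-6-(2,5-dimethoxy-3-methylphenyl)-4-methyl-2-oxohex-4-en-1-yl]-1,2-dimethylcyclopentyl]-4-hydroxy-4-methylpent-2-en-1-one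
Conditions: Dess–Martin periodinane (3 equiv), pyridine, CH2Cl2, 0 °C → rt
Reagents that add atoms: none
Why: Dess–Martin oxidation converts both secondary carbinols (C5 and C12) into ketones under near-neutral conditions that should not move the β,γ-alkene into conjugation, and the tertiary alcohol cannot be oxidised.

Step 25
Reactants: 38 dimethyl ether diketone
Product: 40 (2E)-1-[(1S,2S)-2-[(4Z)-6-(2,5-dihydroxy-3-methylphenyl)-4-methyl-2-oxohex-4-en-1-yl]-1,2-dimethylcyclopentyl]-4-hydroxy-4-methylpent-2-en-1-one (target), via quinone 39 (not isolated)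
Conditions: (NH4)2Ce(NO3)6, MeCN/H2O, 0 °C; then Na2S2O4, H2O/EtOAc, rt
Reagents that add atoms: water O
Why: Oxidative demethylation of the 1,4-dimethoxyarene gives the benzoquinone, and dithionite reduction returns the hydroquinone under near-neutral conditions that spare the skipped enone, the enone and the tertiary alcohol.

**Compound list**

1 | biacetyl (butane-2,3-dione) | CC(=O)C(C)=O | starting material
2 | dimethyl 3-oxopentanedioate | COC(=O)CC(=O)CC(=O)OC | starting material
3 | tetramethyl cis-3,7-dihydroxy-1,5-dimethylbicyclo[3.3.0]octa-2,6-diene-2,4,6,8-tetracarboxylate (C4, C8 undefined) | COC(=O)C1=C(O)C(C(=O)OC)[C@]2(C)C(C(=O)OC)=C(O)C(C(=O)OC)[C@]12C | intermediate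
4 | cis-1,5-dimethylbicyclo[3.3.0]octane-3,7-dione | O=C1C[C@]2(C)CC(=O)C[C@]2(C)C1 | intermediate
5 | 7,7-(ethylenedioxy)-cis-1,5-dimethylbicyclo[3.3.0]octan-3-one | O=C1C[C@]2(C)CC3(OCCO3)C[C@]2(C)C1 | intermediate
6 | hydrazone of 5 | NN=C1C[C@]2(C)CC3(OCCO3)C[C@]2(C)C1 | intermediate
7 | 3,3-(ethylenedioxy)-cis-1,5-dimethylbicyclo[3.3.0]octane | C1C[C@]2(C)CC3(OCCO3)C[C@]2(C)C1 | intermediate
8 | cis-1,5-dimethylbicyclo[3.3.0]octan-3-one (meso) | O=C1C[C@]2(C)CCC[C@]2(C)C1 | intermediate
9 | (1R,5S)-1,5-dimethyl-3-(trimethylsilyloxy)bicyclo[3.3.0]oct-2-ene | C[Si](C)(C)OC1=C[C@@]2(C)CCC[C@@]2(C)C1 | intermediate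
10 | trimethylsilyl 2-[(1S,2S)-2-[hydroperoxy(methoxy)methyl]-1,2-dimethylcyclopentyl]acetate (acetal carbon undefined) | C[Si](C)(C)OC(=O)C[C@]1(C)CCC[C@]1(C)C(OC)OO | intermediate
11 | 2-[(1S,2S)-2-(hydroxymethyl)-1,2-dimethylcyclopentyl]acetic acid | OC(=O)C[C@]1(C)CCC[C@]1(C)CO | intermediate
12 | (4aS,7aS)-4a,7a-dimethylhexahydrocyclopenta[c]pyran-3(1H)-one | O=C1C[C@]2(C)CCC[C@]2(C)CO1 | intermediate
13 | 2-[(1S,2S)-2-(hydroxymethyl)-1,2-dimethylcyclopentyl]-N-methoxy-N-methylacetamide | CON(C)C(=O)C[C@]1(C)CCC[C@]1(C)CO | intermediate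
14 | 2-[(1S,2S)-2-(tert-butyldimethylsilyloxymethyl)-1,2-dimethylcyclopentyl]-N-methoxy-N-methylacetamide | CON(C)C(=O)C[C@]1(C)CCC[C@]1(C)CO[Si](C)(C)C(C)(C)C | intermediate
15 | 2-[(1S,2S)-2-(tert-butyldimethylsilyloxymethyl)-1,2-dimethylcyclopentyl]acetaldehyde | O=CC[C@]1(C)CCC[C@]1(C)CO[Si](C)(C)C(C)(C)C | intermediate
16 | 3-methylbut-2-enoic acid | CC(C)=CC(=O)O | starting material
17 | dilithium 3-methylbuta-1,3-diene-1,1-diolate (dianion of 16) | [Li+].[Li+].C=C(C)C=C([O-])[O-] | intermediate
18 | (2Z)-6-[(1S,2S)-2-(tert-butyldimethylsilyloxymethyl)-1,2-dimethylcyclopentyl]-5-hydroxy-3-methylhex-2-enoic acid (C5 epimers) | C/C(=C/C(=O)O)CC(O)C[C@]1(C)CCC[C@]1(C)CO[Si](C)(C)C(C)(C)C | intermediate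
19 | 6-{[(1S,2S)-2-(tert-butyldimethylsilyloxymethyl)-1,2-dimethylcyclopentyl]methyl}-4-methyl-5,6-dihydro-2H-pyran-2-one (C6 epimers) | CC1=CC(=O)OC(C1)C[C@]2(C)CCC[C@]2(C)CO[Si](C)(C)C(C)(C)C | intermediate
20 | (2Z)-6-[(1S,2S)-2-(tert-butyldimethylsilyloxymethyl)-1,2-dimethylcyclopentyl]-3-methylhex-2-ene-1,5-diol | C/C(=C/CO)CC(O)C[C@]1(C)CCC[C@]1(C)CO[Si](C)(C)C(C)(C)C | intermediate
21 | 1-acetate of 20 | C/C(=C/COC(C)=O)CC(O)C[C@]1(C)CCC[C@]1(C)CO[Si](C)(C)C(C)(C)C | intermediate
22 | 1-acetate 5-triisopropylsilyl ether of 20 | C/C(=C/COC(C)=O)CC(O[Si](C(C)C)(C(C)C)C(C)C)C[C@]1(C)CCC[C@]1(C)CO[Si](C)(C)C(C)(C)C | intermediate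
23 | (2Z)-6-[(1S,2S)-2-(tert-butyldimethylsilyloxymethyl)-1,2-dimethylcyclopentyl]-3-methyl-5-(triisopropylsilyloxy)hex-2-en-1-ol | C/C(=C/CO)CC(O[Si](C(C)C)(C(C)C)C(C)C)C[C@]1(C)CCC[C@]1(C)CO[Si](C)(C)C(C)(C)C | intermediate
24 | tert-butyl{[(1S,2S)-2-[(4Z)-6-bromo-4-methyl-2-(triisopropylsilyloxy)hex-4-en-1-yl]-1,2-dimethylcyclopentyl]methoxy}dimethylsilane | C/C(=C/CBr)CC(O[Si](C(C)C)(C(C)C)C(C)C)C[C@]1(C)CCC[C@]1(C)CO[Si](C)(C)C(C)(C)C | intermediate
25 | 4-methoxy-2-methylphenol | COc1ccc(O)c(C)c1 | starting material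
26 | 2-bromo-4-methoxy-6-methylphenol | COc1cc(C)c(O)c(Br)c1 | intermediate
27 | 1-bromo-2,5-dimethoxy-3-methylbenzene | COc1cc(C)c(OC)c(Br)c1 | intermediate
28 | (2,5-dimethoxy-3-methylphenyl)lithium | [Li]c1cc(OC)cc(C)c1OC | intermediate
29 | (2,5-dimethoxy-3-methylphenyl)copper | [Cu]c1cc(OC)cc(C)c1OC | intermediate
30 | tert-butyl{[(1S,2S)-2-[(4Z)-6-(2,5-dimethoxy-3-methylphenyl)-4-methyl-2-(triisopropylsilyloxy)hex-4-en-1-yl]-1,2-dimethylcyclopentyl]methoxy}dimethylsilane | C/C(=C/Cc1cc(OC)cc(C)c1OC)CC(O[Si](C(C)C)(C(C)C)C(C)C)C[C@]1(C)CCC[C@]1(C)CO[Si](C)(C)C(C)(C)C | intermediate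
31 | [(1S,2S)-2-[(4Z)-6-(2,5-dimethoxy-3-methylphenyl)-4-methyl-2-(triisopropylsilyloxy)hex-4-en-1-yl]-1,2-dimethylcyclopentyl]methanol | C/C(=C/Cc1cc(OC)cc(C)c1OC)CC(O[Si](C(C)C)(C(C)C)C(C)C)C[C@]1(C)CCC[C@]1(C)CO | intermediate
32 | (1S,2S)-2-[(4Z)-6-(2,5-dimethoxy-3-methylphenyl)-4-methyl-2-(triisopropylsilyloxy)hex-4-en-1-yl]-1,2-dimethylcyclopentane-1-carbaldehyde | C/C(=C/Cc1cc(OC)cc(C)c1OC)CC(O[Si](C(C)C)(C(C)C)C(C)C)C[C@]1(C)CCC[C@]1(C)C=O | intermediate
33 | 2-methylbut-3-yn-2-ol | CC(C)(O)C#C | starting material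
34 | (3E)-2-methyl-4-(tributylstannyl)but-3-en-2-ol | CC(C)(O)/C=C/[Sn](CCCC)(CCCC)CCCC | intermediate
35 | lithium (3E)-4-lithio-2-methylbut-3-en-2-olate | [Li]/C=C/C(C)(C)O[Li] | intermediate
36 | (2E)-1-[(1S,2S)-2-[(4Z)-6-(2,5-dimethoxy-3-methylphenyl)-4-methyl-2-(triisopropylsilyloxy)hex-4-en-1-yl]-1,2-dimethylcyclopentyl]-4-methylpent-2-ene-1,4-diol | C/C(=C/Cc1cc(OC)cc(C)c1OC)CC(O[Si](C(C)C)(C(C)C)C(C)C)C[C@]1(C)CCC[C@]1(C)C(O)/C=C/C(C)(C)O | intermediate
37 | (2E)-1-[(1S,2S)-2-[(4Z)-6-(2,5-dimethoxy-3-methylphenyl)-2-hydroxy-4-methylhex-4-en-1-yl]-1,2-dimethylcyclopentyl]-4-methylpent-2-ene-1,4-diol | C/C(=C/Cc1cc(OC)cc(C)c1OC)CC(O)C[C@]1(C)CCC[C@]1(C)C(O)/C=C/C(C)(C)O | intermediate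
38 | (2E)-1-[(1S,2S)-2-[(4Z)-6-(2,5-dimethoxy-3-methylphenyl)-4-methyl-2-oxohex-4-en-1-yl]-1,2-dimethylcyclopentyl]-4-hydroxy-4-methylpent-2-en-1-one | C/C(=C/Cc1cc(OC)cc(C)c1OC)CC(=O)C[C@]1(C)CCC[C@]1(C)C(=O)/C=C/C(C)(C)O | intermediate
39 | 2-methyl-1,4-benzoquinone bearing the full side chain at C6 (quinone of the target) | C/C(=C/CC1=CC(=O)C=C(C)C1=O)CC(=O)C[C@]2(C)CCC[C@]2(C)C(=O)/C=C/C(C)(C)O | intermediate
40 | (2E)-1-[(1S,2S)-2-[(4Z)-6-(2,5-dihydroxy-3-methylphenyl)-4-methyl-2-oxohex-4-en-1-yl]-1,2-dimethylcyclopentyl]-4-hydroxy-4-methylpent-2-en-1-one | C/C(=C/Cc1cc(O)cc(C)c1O)CC(=O)C[C@]1(C)CCC[C@]1(C)C(=O)/C=C/C(C)(C)O | target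

**Step count and risks**

Total step count: 25. Longest linear sequence: 22 steps (steps 1–15, 18–20 and 22–25); steps 16–17 and step 21 are side branches.

Most likely to fail:

1. Step 10 (key step). The kinetic α-addition may not revert fast enough, or the dianion may enolise the aldehyde and set off its self-condensation, so that little γ-adduct forms. Fallback, from 15 back to 19: addition of 2-methylallylmagnesium chloride to 15 would give 1-[(1S,2S)-2-(tert-butyldimethylsilyloxymethyl)-1,2-dimethylcyclopentyl]-4-methylpent-4-en-2-ol F1. Acylation with acryloyl chloride and Et3N would give its acrylate F2. Ring-closing metathesis of F2 with the second-generation Grubbs catalyst RuCl2(H2IMes)(PCy3)(=CHPh) in toluene at 80 °C would close the same dihydropyranone 19 across C2=C3, again with ring-enforced Z geometry.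

2. Step 5. Discrimination between the two enantiotopic α-CH2 groups, each next to a quaternary carbon, may be insufficient, which would lower the enantiomeric purity of everything downstream. Fallback, from 8 back to 12: Baeyer–Villiger oxidation of 8 (CF3CO3H, Na2HPO4, CH2Cl2) would give the racemic cis-fused lactone F3. Aminolysis with (S)-1-phenylethylamine and AlMe3 would open it to two diastereomeric hydroxy amides, N-[(1S)-1-phenylethyl]-2-[(1S,2S)-2-(hydroxymethyl)-1,2-dimethylcyclopentyl]acetamide F4 and its (1R,2R) diastereomer F5, to be separated by crystallisation or chromatography. Heating F4 with p-TsOH in toluene would reclose the lactone with loss of the amine and deliver 12 as a single enantiomer.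

3. Step 7. The hydroxy amide, with two quaternary carbons in its tether, may reclose to the lactone during work-up before it can be silylated. Fallback, from 12 back to 15: reduction of 12 with i-Bu2AlH (1.1 equiv, −78 °C) would give the lactol (4aS,7aS)-4a,7a-dimethyloctahydrocyclopenta[c]pyran-3-ol F6. Wittig methylenation with Ph3P=CH2 would trap its open form as [(1S,2S)-1,2-dimethyl-2-(prop-2-en-1-yl)cyclopentyl]methanol F7. Silylation (t-BuMe2SiCl, imidazole, DMF) would give the silyl ether F8, and ozonolysis of F8 (O3, CH2Cl2, −78 °C; PPh3) would return aldehyde 15.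

**Further compounds**

F1 | step 10 | 1-[(1S,2S)-2-(tert-butyldimethylsilyloxymethyl)-1,2-dimethylcyclopentyl]-4-methylpent-4-en-2-ol | C=C(C)CC(O)C[C@]1(C)CCC[C@]1(C)CO[Si](C)(C)C(C)(C)C
F2 | step 10 | 1-[(1S,2S)-2-(tert-butyldimethylsilyloxymethyl)-1,2-dimethylcyclopentyl]-4-methylpent-4-en-2-yl prop-2-enoate | C=CC(=O)OC(CC(C)=C)C[C@]1(C)CCC[C@]1(C)CO[Si](C)(C)C(C)(C)C
F3 | step 5 | racemic cis-4a,7a-dimethylhexahydrocyclopenta[c]pyran-3(1H)-one | O=C1CC2(C)CCCC2(C)CO1
F4 | step 5 | N-[(1S)-1-phenylethyl]-2-[(1S,2S)-2-(hydroxymethyl)-1,2-dimethylcyclopentyl]acetamide | C[C@H](NC(=O)C[C@]1(C)CCC[C@]1(C)CO)c1ccccc1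
F5 | step 5 | N-[(1S)-1-phenylethyl]-2-[(1R,2R)-2-(hydroxymethyl)-1,2-dimethylcyclopentyl]acetamide | C[C@H](NC(=O)C[C@@]1(C)CCC[C@@]1(C)CO)c1ccccc1
F6 | step 7 | (4aS,7aS)-4a,7a-dimethyloctahydrocyclopenta[c]pyran-3-ol (anomers) | OC1C[C@]2(C)CCC[C@]2(C)CO1
F7 | step 7 | [(1S,2S)-1,2-dimethyl-2-(prop-2-en-1-yl)cyclopentyl]methanol | C=CC[C@]1(C)CCC[C@]1(C)CO
F8 | step 7 | tert-butyl{[(1S,2S)-1,2-dimethyl-2-(prop-2-en-1-yl)cyclopentyl]methoxy}dimethylsilane | C=CC[C@]1(C)CCC[C@]1(C)CO[Si](C)(C)C(C)(C)C
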